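Ring A of the flavone (C4a, C5, C6, C7, C8, C8a) carries oxygen on C5, C7 and C8a and the C4 carbonyl on C4a, which is the alternating pattern of a folded poly-β-keto chain. It is therefore opened at C4a–C5 (equivalent to C4a–C8a until ring C exists). This leads back to an acyclic methyl 3,5,7-trioxonon-8-enoate that bears the 4-prenyloxyphenyl ring B on C9. One magnesium-alkoxide Claisen closure converts this cinnamoyl triketo ester into the 2',4',6'-trihydroxychalcone, delivering all six ring A carbons and its three oxygens in aromatic form at once. Ring C, the C3 oxygen and both methyl ethers follow through oxa-Michael closure, alkaline peroxide oxidation and two chelation-guided methylations.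

Key step: step 5

Remark on stereochemistry: the target has no stereocentre and no stereogenic axis, so it is achiral and no enantiomer has to be selected. The E alkene of the cinnamoyl unit comes from 1. C2/C3 of 10, 11 and 13 are racemic and disappear when ring C becomes aromatic.

Remark on locants: C1–C9 denote the chain of 8 (C1 = ester carbonyl); flavone locants are used for ring atoms. O2' and O6' of 9 are equivalent, so chain C1 becomes C5 or C8a without distinction.

Remark on isomer pairs: 2',6'-dihydroxychalcones close readily to 5-hydroxyflavanones. The route uses this on purpose. The pairs 9/10 and 12/11 interconvert in base, so any mixture converges in step 7.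

Step 1
Reactants: 1 (E)-4-hydroxycinnamic acid; 2 prenyl bromide (1-bromo-3-methylbut-2-ene)
Product: 3 3-methylbut-2-enyl (E)-3-[4-(3-methylbut-2-enyloxy)phenyl]prop-2-enoate
Conditions: 2 (2.3 equiv), K2CO3 (3 equiv), DMF, rt
Reagents that add atoms: none
Why: Double SN2 alkylation (Williamson ether synthesis at the phenoxide plus carboxylate esterification) with a reactive primary allylic bromide under mild carbonate conditions leaves the E alkene untouched and gives an ester that already serves as the acyl donor for step 2.

Step 2
Reactants: 3 3-methylbut-2-enyl (E)-3-[4-(3-methylbut-2-enyloxy)phenyl]prop-2-enoate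
Product: 4 (E)-N-methoxy-N-methyl-3-[4-(3-methylbut-2-enyloxy)phenyl]prop-2-enamide
Conditions: MeNH(OMe)·HCl (1.6 equiv), iPrMgCl (3.1 equiv), THF, −20 → 0 °C; cold 1 M HCl
Reagents that add atoms: N,O-dimethylhydroxylamine hydrochloride, CNOC.Cl
Why: The chloromagnesium amide made in situ attacks the ester carbonyl directly (magnesium-amide aminolysis to a Weinreb amide), and because the electron-rich cinnamate is a poor Michael acceptor the E geometry and the aryl prenyl ether should be retained.

Step 3
Reactants: 5 dehydroacetic acid (3-acetyl-4-hydroxy-6-methylpyran-2-one)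
Product: 6 methyl 3,5-dioxohexanoate
Conditions: Mg(OMe)2 (2 equiv, commercial solution), MeOH, reflux; cold 2 M HCl
Reagents that add atoms: magnesium methoxide, C[O-].C[O-].[Mg+2]; methanol, CO
Why: Methoxide removes the 3-acetyl group by retro-Claisen cleavage and opens the pyranone lactone, and magnesium chelation of the resulting 3,5-dioxo ester holds it in the open-chain form until acidification.

Step 4
Reactants: 6 methyl 3,5-dioxohexanoate; 4 (E)-N-methoxy-N-methyl-3-[4-(3-methylbut-2-enyloxy)phenyl]prop-2-enamide
Product: 8 methyl (E)-3,5,7-trioxo-9-[4-(3-methylbut-2-enyloxy)phenyl]non-8-enoate, via trilithium trienolate 7 (not isolated)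
Conditions: 6 (1.3 equiv), LDA (commercial, 3.0 equiv per 6), THF, −78 → 0 °C; then 4 (1.0 equiv), −78 → −20 °C; AcOH/THF quench at −78 °C, cold pH 5 work-up
Reagents that add atoms: none
Why: Three equivalents of LDA remove the C4, C2 and finally a terminal methyl proton, and the last-formed, most basic terminal carbanion adds 1,2 to the Weinreb amide to give a chelated tetrahedral adduct that survives until the cold acid quench (Weinreb ketone synthesis with a poly-β-carbonyl polyanion), which blocks over-addition, proton exchange with the product and premature cyclisation.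

Step 5
Reactants: 8 methyl (E)-3,5,7-trioxo-9-[4-(3-methylbut-2-enyloxy)phenyl]non-8-enoate
Product: 9 (E)-3-[4-(3-methylbut-2-enyloxy)phenyl]-1-(2,4,6-trihydroxyphenyl)prop-2-en-1-one (2',4',6'-trihydroxy-4-prenyloxychalcone)
Conditions: Mg(OMe)2 (5 equiv), dry MeOH, N2, rt → 60 °C; poured into ice-cold 1 M HCl/EtOAc, used at once
Reagents that add atoms: none
Why: Excess magnesium methoxide turns 8 into a chelated polyenolate in which the two most acidic positions, C4–H and C6–H, are deprotonated, so all three ketone carbonyls are masked as enolates, the ester carbon C1 remains the only real electrophile, and C6 adds to it. The tetrahedral adduct expels methoxide, and the 2-acylcyclohexane-1,3,5-trione so formed enolises three times to the aromatic acylphloroglucinol, whose phenoxide formation drives the sequence forward. The closest known reaction type is the base-mediated intramolecular Claisen (Dieckmann-type) cyclisation of 3,5,7-triketo esters to 2-acylphloroglucinols, the laboratory counterpart of chalcone-synthase folding. Ring A is the only ring closed, in a 6-exo-trig mode at the ester carbonyl through the new C6–C1 bond (C4a–C5 of the flavone), no stereocentre is created, and the E alkene is a spectator. The selectivity required is Claisen folding ahead of C2-to-C7 aldol folding, enol lactonisation to a 4-hydroxypyran-2-one and enol-oxygen addition to C9: the cinnamoyl carbonyl C7 and its β-carbon C9 are weakened as electrophiles by conjugation with the 4-alkoxyphenyl donor and by enolisation, and dry methanolic methoxide neither hydrolyses the ester nor tolerates the pyranone, which it reopens to 8. Magnesium chelation between the 2'-oxide and the ketone should keep the product in the open chalcone form until the fast cold acid quench.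

Step 6
Reactants: 9 2',4',6'-trihydroxy-4-prenyloxychalcone
Product: 11 (±)-5-hydroxy-7-methoxy-2-[4-(3-methylbut-2-enyloxy)phenyl]chroman-4-one, via 5,7-dihydroxyflavanone 10 (not isolated)
Conditions: K2CO3 (1.5 equiv), acetone, reflux; then Me2SO4 (1.05 equiv), reflux
Reagents that add atoms: dimethyl sulfate, COS(=O)(=O)OC
Why: Carbonate triggers the 6-endo-trig oxa-Michael closure typical of 2',6'-dihydroxychalcones to racemic 10, whose 7-OH is a vinylogous acid and the only non-chelated phenol, so one equivalent of the hard methylating agent should give the 7-methyl ether (Williamson-type O-methylation) while the hydrogen-bonded 5-OH stays free and the racemic C2 centre is erased in step 7.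

Step 7
Reactants: 11 (±)-5-hydroxy-7-methoxy-2-[4-(3-methylbut-2-enyloxy)phenyl]chroman-4-one
Product: 14 3,5-dihydroxy-7-methoxy-2-[4-(3-methylbut-2-enyloxy)phenyl]chromen-4-one, via ring-opened chalcone 12 (not isolated), via trans-dihydroflavonol 13 (not isolated)
Conditions: 2 M aq NaOH (10 equiv), MeOH, rt; then 30% H2O2 (6 equiv), 0 °C → rt; 1 M HCl
Reagents that add atoms: hydrogen peroxide, OO
Why: In this Algar–Flynn–Oyamada reaction strong base reopens 11 by E1cB to the chalcone phenoxide 12, hydroperoxide oxygenates Cα of the enone while an ortho phenoxide bonds to the benzylic Cβ (a six-ring closure favoured over the aurone-forming five-ring mode by the cation-stabilising 4-alkoxyphenyl group and by the absence of a bulky 6'-alkoxy substituent), and excess peroxide dehydrogenates 13 to the flavonol, the isolated prenyl alkene being inert to nucleophilic HOO−.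

Step 8
Reactants: 14 3,5-dihydroxy-7-methoxy-2-[4-(3-methylbut-2-enyloxy)phenyl]chromen-4-one
Product: 15 5-hydroxy-3,7-dimethoxy-2-[4-(3-methylbut-2-enyloxy)phenyl]chromen-4-one (target)
Conditions: Me2SO4 (1.05 equiv), K2CO3 (1.2 equiv), acetone, rt → 40 °C
Reagents that add atoms: dimethyl sulfate, COS(=O)(=O)OC
Why: The enolic 3-OH is more acidic and held only by a weak five-membered hydrogen bond, whereas the 5-OH sits in a strong six-membered chelate with C4=O, so one equivalent of dimethyl sulfate with carbonate should methylate O3 alone (selective Williamson-type partial methylation of a flavonol).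

Compound list
1 | (E)-4-hydroxycinnamic acid | O=C(O)/C=C/c1ccc(O)cc1 | starting material
2 | prenyl bromide | CC(C)=CCBr | starting material
3 | 3-methylbut-2-enyl (E)-3-[4-(3-methylbut-2-enyloxy)phenyl]prop-2-enoate | CC(C)=CCOC(=O)/C=C/c1ccc(OCC=C(C)C)cc1 | intermediate
4 | (E)-N-methoxy-N-methyl-3-[4-(3-methylbut-2-enyloxy)phenyl]prop-2-enamide | CON(C)C(=O)/C=C/c1ccc(OCC=C(C)C)cc1 | intermediate
5 | dehydroacetic acid | CC(=O)C1=C(O)C=C(C)OC1=O | starting material
6 | methyl 3,5-dioxohexanoate | COC(=O)CC(=O)CC(C)=O | intermediate
7 | trilithium trienolate of 6 (formed in situ) | [Li+].[Li+].[Li+].C=C([O-])C=C([O-])C=C([O-])OC | intermediate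
8 | methyl (E)-3,5,7-trioxo-9-[4-(3-methylbut-2-enyloxy)phenyl]non-8-enoate (drawn as the triketo tautomer, largely enolised) | COC(=O)CC(=O)CC(=O)CC(=O)/C=C/c1ccc(OCC=C(C)C)cc1 | intermediate
9 | (E)-2',4',6'-trihydroxy-4-(prenyloxy)chalcone | O=C(/C=C/c1ccc(OCC=C(C)C)cc1)c1c(O)cc(O)cc1O | intermediate
10 | (±)-5,7-dihydroxy-2-[4-(3-methylbut-2-enyloxy)phenyl]chroman-4-one (formed in situ) | O=C1CC(c2ccc(OCC=C(C)C)cc2)Oc2cc(O)cc(O)c12 | intermediate
11 | (±)-5-hydroxy-7-methoxy-2-[4-(3-methylbut-2-enyloxy)phenyl]chroman-4-one | COc1cc(O)c2c(c1)OC(c1ccc(OCC=C(C)C)cc1)CC2=O | intermediate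
12 | (E)-2',6'-dihydroxy-4'-methoxy-4-(prenyloxy)chalcone (formed in situ) | COc1cc(O)c(C(=O)/C=C/c2ccc(OCC=C(C)C)cc2)c(O)c1 | intermediate
13 | (±)-trans-3,5-dihydroxy-7-methoxy-2-[4-(3-methylbut-2-enyloxy)phenyl]chroman-4-one (2R*,3R*, racemic, one enantiomer drawn, formed in situ) | CC(C)=CCOc1ccc(cc1)[C@@H]1[C@H](C(=O)c2c(O1)cc(OC)cc2O)O | intermediate
14 | 3,5-dihydroxy-7-methoxy-2-[4-(3-methylbut-2-enyloxy)phenyl]chromen-4-one | COc1cc(O)c2c(=O)c(O)c(-c3ccc(OCC=C(C)C)cc3)oc2c1 | intermediate
15 | 5-hydroxy-3,7-dimethoxy-2-[4-(3-methylbut-2-enyloxy)phenyl]chromen-4-one | COc1cc(O)c2c(=O)c(OC)c(-c3ccc(OCC=C(C)C)cc3)oc2c1 | target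

Total step count: 8. Longest linear sequence: 7 (steps 1, 2, 4, 5, 6, 7, 8); step 3 is a one-step side branch.

Steps most likely to fail

Step 5.
- **What may go wrong:** The polyketo chain may fold the wrong way. The competing processes are carbon C2 adding to C7 with aromatising dehydration, enol oxygen acylation at C1, and enol oxygen addition to C9. The electron-rich product may also be lost to air oxidation before the quench.
- **Fallback:** Ring A is bought instead of built. Setting out from 2, 4-hydroxybenzaldehyde is O-alkylated (K2CO3, DMF) to 4-(3-methylbut-2-enyloxy)benzaldehyde F1. F1 is condensed with commercial 2',6'-dihydroxy-4'-methoxyacetophenone in a Claisen–Schmidt reaction (KOH, EtOH/H2O, rt).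
- **Return to the route:** This gives chalcone 12, which is taken directly into the peroxide stage of step 7.

Step 7.
- **What may go wrong:** Closure of the five-membered ring at Cα may compete with six-ring closure at Cβ. Peroxide addition to the doubly deprotonated enone may be slow. The electron-rich flavonol may suffer oxidative cleavage on long exposure.
- **Fallback:** Oxidation and ring closure are separated so that no phenoxide is present while the oxygen is installed. Setting out from 11, NaH and MOMCl in DMF open the flavanone and cap both phenoxides, giving (E)-4'-methoxy-2',6'-bis(methoxymethoxy)-4-(prenyloxy)chalcone F2. Weitz–Scheffer epoxidation (H2O2, NaOH, MeOH) gives the racemic trans-epoxide F3. Dilute HCl in MeOH at about 40 °C removes both acetals and lets a freed phenol open the epoxide at the benzylic carbon.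
- **Return to the route:** The sequence comes back at 13, which the alkaline peroxide of step 7 dehydrogenates to 14.

Step 4.
- **What may go wrong:** The third deprotonation may be incomplete, conjugate addition to the cinnamoyl unit may compete, or the sensitive triketo ester may cyclise during work-up and purification.
- **Fallback:** The ester terminus is masked, only a dianion is needed, and the chain is released under neutral conditions. Commercial 2,2,6-trimethyl-1,3-dioxin-4-one is deprotonated (LDA, THF, −78 °C) and C-acylated with acetyl chloride to 2,2-dimethyl-6-(2-oxopropyl)-1,3-dioxin-4-one F4. Setting out from 4, the dianion of F4 (2 equiv LDA) is acylated by this Weinreb amide to the diketo-dioxinone F5. Heating F5 in toluene with methanol (about 110 °C) causes retro-[4+2] loss of acetone to the acylketene F6.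
- **Return to the route:** Methanol traps F6 to give 8.

Further compounds
F1 | step 5 | 4-(3-methylbut-2-enyloxy)benzaldehyde | CC(C)=CCOc1ccc(C=O)cc1
F2 | step 7 | (E)-1-[4-methoxy-2,6-bis(methoxymethoxy)phenyl]-3-[4-(3-methylbut-2-enyloxy)phenyl]prop-2-en-1-one | COCOc1cc(OC)cc(OCOC)c1C(=O)/C=C/c1ccc(OCC=C(C)C)cc1
F3 | step 7 | (±)-trans-[4-methoxy-2,6-bis(methoxymethoxy)phenyl]{3-[4-(3-methylbut-2-enyloxy)phenyl]oxiran-2-yl}methanone (racemic, one enantiomer drawn) | COCOc1cc(OC)cc(OCOC)c1C(=O)[C@@H]1O[C@H]1c1ccc(OCC=C(C)C)cc1
F4 | step 4 | 2,2-dimethyl-6-(2-oxopropyl)-1,3-dioxin-4-one | CC(=O)CC1=CC(=O)OC(C)(C)O1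
F5 | step 4 | (E)-2,2-dimethyl-6-{6-[4-(3-methylbut-2-enyloxy)phenyl]-2,4-dioxohex-5-enyl}-1,3-dioxin-4-one | CC1(C)OC(=O)C=C(CC(=O)CC(=O)/C=C/c2ccc(OCC=C(C)C)cc2)O1
F6 | step 4 | (E)-9-[4-(3-methylbut-2-enyloxy)phenyl]nona-1,8-diene-1,3,5,7-tetraone (acylketene, transient) | O=C=CC(=O)CC(=O)CC(=O)/C=C/c1ccc(OCC=C(C)C)cc1
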